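**Strategy**

1. Retrosynthetic cuts: a CO2 unit is put back between the ketone α-CH2 and the phenol oxygen, so the aryl ketone carbon, the CH2 and the phenol O become C4, C3 and O1 of a 4-hydroxy-5-methylcoumarin. The bond from that C3 to the quaternary carbon is then cut by a retro-[3,3] shift, which returns the C15 chain to O4 as a linear (2E,6E)-farnesyl ether. The O4–CH2 bond and the pyranone are cut last.
2. Forward order: the pyranone is closed on the purchased arene (1 + 2 → 4), farnesol 5 is joined at O4 (6), the chain is transposed to C3 (8), and the pyranone is opened with loss of its C2 as CO2 (10). The benzene ring is the only ring that remains.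
3. Enabling feature: a 2-hydroxy-6-methylphenyl ketone whose α-CH2 carries a quaternary carbon with methyl, vinyl and homogeranyl is a decarboxylated 4-hydroxy-5-methylcoumarin bearing a farnesyl group bound through its C3'. That is the pattern an O4-to-C3 Claisen shift leaves behind.
4. Stereochemistry: the single quaternary centre is set in the Claisen step by a chiral guanidinium hydrogen-bond donor acting through a chair transition state on the 2'E alkene. It is S while attached to the coumarin and R in the target, with the same spatial arrangement. Both trisubstituted E alkenes come with farnesol.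

Key step: step 3

Assumption: the sense of induction of the guanidinium salt on a 4-allyloxycoumarin is not known. The route is written with the catalyst from whichever enantiomer of trans-cyclohexane-1,2-diamine delivers the drawn product; the configuration of 8 is to be checked at that stage, which settles the choice. The catalyst is a known salt, made separately and counted as a reagent.

Farnesyl atoms carry primed locants (C1' is the OCH2 carbon).

**Step 1**
Reactants: 1 2'-hydroxy-6'-methylacetophenone; 2 diethyl carbonate
Product: 4 4-hydroxy-5-methylcoumarin, via ethyl 3-(2-hydroxy-6-methylphenyl)-3-oxopropanoate 3 (not isolated)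
Conditions: NaH (4 equiv), 2 (3 equiv), toluene, 0 °C then 110 °C; aq. HCl work-up
Reagents that add atoms: none
Why: Crossed Claisen condensation of the phenoxide–enolate of the methyl ketone with the carbonate, then lactonisation of the β-keto ester onto the phenoxide, is the standard way from 2'-hydroxyacetophenones to 4-hydroxycoumarins and is driven by formation of the stable coumarin enolate.

**Step 2**
Reactants: 4 4-hydroxy-5-methylcoumarin; 5 (2E,6E)-farnesol
Product: 6 5-methyl-4-{[(2E,6E)-3,7,11-trimethyldodeca-2,6,10-trien-1-yl]oxy}coumarin
Conditions: PPh3, DIAD, THF, 0 °C to rt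
Reagents that add atoms: none
Why: In this Mitsunobu reaction the acidic enol of 4 protonates the betaine and its O4 displaces the oxyphosphonium group at the primary C1' by SN2, which should give the O4 ether with both E alkenes untouched and without the C3-alkylation that allyl halide and base bring.

**Step 3**
Reactants: 6 5-methyl-4-{[(2E,6E)-3,7,11-trimethyldodeca-2,6,10-trien-1-yl]oxy}coumarin
Product: 8 4-hydroxy-5-methyl-3-[(3S,6E)-3,7,11-trimethyldodeca-1,6,10-trien-3-yl]coumarin, via chromane-2,4-dione keto tautomer 7 (not isolated)
Conditions: N,N'-bis[trans-2-(2-phenyl-1H-pyrrol-1-yl)cyclohexyl]guanidinium tetrakis[3,5-bis(trifluoromethyl)phenyl]borate (20 mol%) in the antipode that leads to the S adduct, hexanes/toluene, 30–35 °C, 3–5 d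
Reagents that add atoms: none
Why: Proposed new method: the ether is a cyclic β-alkoxy enoate in which O4 and the lactone C=O lie on either side of C3, so a C2-symmetric guanidinium can hold it by N–H···O hydrogen bonds and stabilise the vinylogous carboxylate that builds up as the O4–C1' bond breaks and the C3–C3' bond forms in a concerted, polarised chair-like [3,3] shift, the trisubstituted farnesyl terminus carrying the matching partial positive charge. The closest known reaction types are the chiral guanidinium-catalysed enantioselective Claisen rearrangement of O-allyl enol ethers of β-keto esters and the thermal Claisen rearrangement of 4-(3,3-dialkylallyloxy)coumarins to 3-(1,1-dialkylallyl)-4-hydroxycoumarins; what is new is their combination on a coumarin with a 3,3-disubstituted allyl terminus. No ring is closed, since the pyranone is already in place and the first-formed dione 7 only enolises to 8. The quaternary centre is controlled by the catalyst, which has to select one face of the C3=C4 enol ether, and by the chair geometry, which passes that choice through the fixed 2'E alkene to one face of C3' (the centre at C3 of 7 disappears on enolisation). Besides this enantioface selection the step needs chair over boat and [3,3] over [1,3] shift or ionisation, which the E alkene, the non-polar solvent and a temperature about a hundred degrees below that of the uncatalysed rearrangement should secure, the same mildness keeping the racemic background, the abnormal Claisen pathway and the addition of the 4-OH to the new vinyl group out of play. The peri methyl group at C5 pushes the O4–CH2 bond toward C3 and thus favours the reactive conformer.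

**Step 4**
Reactants: 8 4-hydroxy-5-methyl-3-[(3S,6E)-3,7,11-trimethyldodeca-1,6,10-trien-3-yl]coumarin
Product: 10 (3R,6E)-3-ethenyl-1-(2-hydroxy-6-methylphenyl)-3,7,11-trimethyldodeca-6,10-dien-1-one (target), via ring-opened β-keto acid 9 (not isolated)
Conditions: 5 M aq. NaOH, EtOH, reflux; then 1 M HCl to pH 4 at 0 °C, warm to 45 °C
Reagents that add atoms: sodium hydroxide, [Na+].[OH-] (its oxygen enters the carboxyl group of 9 and leaves again in the CO2; 10 itself keeps only hydrogen from the reagents)
Why: Lactone saponification followed by decarboxylation of the β-keto acid is the classical alkaline degradation of 3-substituted 4-hydroxycoumarins to 2-hydroxyphenyl ketones, and the quaternary centre has no hydrogen to epimerise while the isolated alkenes tolerate hot alkali and dilute acid.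

**Compound list**

1 | 2'-hydroxy-6'-methylacetophenone | CC(=O)c1c(C)cccc1O | starting material
2 | diethyl carbonate | CCOC(=O)OCC | starting material
3 | ethyl 3-(2-hydroxy-6-methylphenyl)-3-oxopropanoate (sodium salt in the flask) | CCOC(=O)CC(=O)c1c(C)cccc1O | intermediate
4 | 4-hydroxy-5-methylcoumarin | Cc1cccc2oc(=O)cc(O)c12 | intermediate
5 | (2E,6E)-farnesol, (2E,6E)-3,7,11-trimethyldodeca-2,6,10-trien-1-ol | OC/C=C(\C)CC/C=C(\C)CCC=C(C)C | starting material
6 | 5-methyl-4-{[(2E,6E)-3,7,11-trimethyldodeca-2,6,10-trien-1-yl]oxy}coumarin | Cc1cccc2oc(=O)cc(OC/C=C(\C)CC/C=C(\C)CCC=C(C)C)c12 | intermediate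
7 | 5-methyl-3-[(3S,6E)-3,7,11-trimethyldodeca-1,6,10-trien-3-yl]chromane-2,4-dione (keto tautomer of 8; C3 of the ring not specified, lost on enolisation) | C=C[C@](C)(CC/C=C(\C)CCC=C(C)C)C1C(=O)Oc2cccc(C)c2C1=O | intermediate
8 | 4-hydroxy-5-methyl-3-[(3S,6E)-3,7,11-trimethyldodeca-1,6,10-trien-3-yl]coumarin | C=C[C@](C)(CC/C=C(\C)CCC=C(C)C)c1c(O)c2c(C)cccc2oc1=O | intermediate
9 | (3S,6E)-3-ethenyl-2-(2-hydroxy-6-methylbenzoyl)-3,7,11-trimethyldodeca-6,10-dienoic acid (both C2 epimers) | C=C[C@](C)(CC/C=C(\C)CCC=C(C)C)C(C(=O)O)C(=O)c1c(C)cccc1O | intermediate
10 | (3R,6E)-3-ethenyl-1-(2-hydroxy-6-methylphenyl)-3,7,11-trimethyldodeca-6,10-dien-1-one | C=C[C@](C)(CC/C=C(\C)CCC=C(C)C)CC(=O)c1c(C)cccc1O | target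

**Count**

Total step count: 4. Longest linear sequence: 4 steps (1 → 4 → 6 → 8 → 10).

**Steps most likely to fail**

Step 3 (proposed new method). The catalyst may bind the rigid, divergent pair of oxygens only weakly, or be tied up by the acidic product. The rearrangement would then stall at mild temperature or run with poor facial selectivity, and heating to compensate would bring in the racemic background reaction. The fallback uses known chemistry and sets out from 6. Thermal Claisen rearrangement in refluxing acetic anhydride with NaOAc (about 140 °C) traps the first-formed enol as its ester, so that neither the abnormal Claisen pathway nor ring closure onto the vinyl group can follow. This should give racemic 4-acetoxy-5-methyl-3-[(6E)-3,7,11-trimethyldodeca-1,6,10-trien-3-yl]coumarin F1. Methanolysis (K2CO3, MeOH, rt) then frees racemic 4-hydroxy-5-methyl-3-[(6E)-3,7,11-trimethyldodeca-1,6,10-trien-3-yl]coumarin F2. The enantiomers are separated by preparative chromatography on a chiral stationary phase. The S enantiomer is 8, where the route is rejoined, and 4-hydroxy-5-methyl-3-[(3R,6E)-3,7,11-trimethyldodeca-1,6,10-trien-3-yl]coumarin F3 is set aside.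

Step 4. Hydroxide has to attack the lactone carbonyl of an electron-rich enolate next to a quaternary carbon. The opening may be sluggish, and at the temperatures then needed hydroxide may add to the ketone instead and cleave the C3–C4 bond (retro-Claisen loss of the aroyl group). The fallback sets out from 8 and blocks C3 so that the enolate cannot form. N-Chlorosuccinimide (CH2Cl2, 0 °C) should chlorinate the enol carbon to give 3-chloro-5-methyl-3-[(3S,6E)-3,7,11-trimethyldodeca-1,6,10-trien-3-yl]chromane-2,4-dione F4, a non-enolisable aryl β-keto ester. This should open with water at about pH 7 (aq. THF, rt) and lose CO2 at once, giving (3S,6E)-2-chloro-3-ethenyl-1-(2-hydroxy-6-methylphenyl)-3,7,11-trimethyldodeca-6,10-dien-1-one F5. Zinc dust in acetic acid then removes the chlorine reductively, and the route is rejoined at 10. The quaternary centre is not touched in any of these operations.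

Step 2. The coumarin anion is ambident, and the peri methyl group at C5 slows attack through O4. Alkylation at the lactone oxygen (2-alkoxychromone) or at C3 may therefore erode regiocontrol. The fallback sets out from 4 and reverses the polarity. POCl3 with benzyltriethylammonium chloride (MeCN, reflux) should give 4-chloro-5-methylcoumarin F6, a vinylogous acid chloride. Addition–elimination at C4 by sodium farnesoxide (from 5 and NaH, THF, 0 °C) can then place the chain only on O4, and the route is rejoined at 6.

**Further compounds**

F1 | step 3 | racemic 4-acetoxy-5-methyl-3-[(6E)-3,7,11-trimethyldodeca-1,6,10-trien-3-yl]coumarin | C=CC(C)(CC/C=C(\C)CCC=C(C)C)c1c(OC(C)=O)c2c(C)cccc2oc1=O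
F2 | step 3 | racemic 4-hydroxy-5-methyl-3-[(6E)-3,7,11-trimethyldodeca-1,6,10-trien-3-yl]coumarin | C=CC(C)(CC/C=C(\C)CCC=C(C)C)c1c(O)c2c(C)cccc2oc1=O
F3 | step 3 | 4-hydroxy-5-methyl-3-[(3R,6E)-3,7,11-trimethyldodeca-1,6,10-trien-3-yl]coumarin | C=C[C@@](C)(CC/C=C(\C)CCC=C(C)C)c1c(O)c2c(C)cccc2oc1=O
F4 | step 4 | 3-chloro-5-methyl-3-[(3S,6E)-3,7,11-trimethyldodeca-1,6,10-trien-3-yl]chromane-2,4-dione (both C3 epimers) | C=C[C@](C)(CC/C=C(\C)CCC=C(C)C)C1(Cl)C(=O)Oc2cccc(C)c2C1=O
F5 | step 4 | (3S,6E)-2-chloro-3-ethenyl-1-(2-hydroxy-6-methylphenyl)-3,7,11-trimethyldodeca-6,10-dien-1-one (both C2 epimers) | C=C[C@](C)(CC/C=C(\C)CCC=C(C)C)C(Cl)C(=O)c1c(C)cccc1O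
F6 | step 2 | 4-chloro-5-methylcoumarin | Cc1cccc2oc(=O)cc(Cl)c12
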